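The 22-membered ring is opened at the C8–C9 midpoint of the unfunctionalised sixteen-carbon chain that links carbon 6 of ring B to carbon 3 of ring A. Because that bond lies as far as possible from the congested diaryl ether oxygen between carbon 1 of ring B and carbon 5 of ring A, and splits the chain into two identical eight-carbon arms, it can be made last by copper-mediated oxidative coupling of two terminal alkynes. This forms the C8–C9 bond and the macrocycle in one operation as a 1,3-diyne that hydrogenation later erases. The precursor is the tri-O-methyl diaryl ether bearing one oct-7-ynyl arm on each ring, both installed together on a dibromo diaryl ether.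

Key step: step 6

Remarks on the chemistry:
- Locants: on ring A, position 1 bears the oxygen substituent, position 3 bears chain carbon C16 and position 5 bears the ether oxygen. On ring B, position 1 bears the ether oxygen, positions 2 and 4 bear oxygen substituents and position 6 bears chain carbon C1. The chain is numbered C1 to C16 from ring B to ring A. The target has no stereocentre.
- Assumption: 2-bromo-4,6-dimethoxybenzaldehyde is taken as purchasable; otherwise it is one Vilsmeier formylation from 1-bromo-3,5-dimethoxybenzene.
- The ring-B bromine is bought in place because bromination of 2,4-dimethoxyphenol would have to choose between the position ortho to the hydroxyl and the doubly methoxy-activated position 5.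

Step 1
Reactants: 1 2-bromo-4,6-dimethoxybenzaldehyde
Product: 3 2-bromo-4,6-dimethoxyphenol, via 2-bromo-4,6-dimethoxyphenyl formate 2 (not isolated)
Conditions: mCPBA, CH2Cl2, 0 °C to rt; aq. Na2S2O3/NaHCO3 wash; then K2CO3, MeOH, rt
Reagents that add atoms: mCPBA (3-chloroperoxybenzoic acid), OOC(=O)c1cccc(Cl)c1
Why: Dakin-type sequence in which Baeyer–Villiger oxidation of the electron-rich benzaldehyde proceeds with migration of the aryl group (methoxy groups ortho and para to the migrating carbon) to give formate 2, whose methanolysis frees the phenol with the bromine and methoxy pattern already fixed by the starting material.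

Step 2
Reactants: 3 2-bromo-4,6-dimethoxyphenol; 4 (3-bromo-5-methoxyphenyl)boronic acid
Product: 5 1-bromo-2-(3-bromo-5-methoxyphenoxy)-3,5-dimethoxybenzene
Conditions: 4 (2.5 equiv), Cu(OAc)2 (1.5 equiv), pyridine, 4 Å molecular sieves, CH2Cl2, air, rt
Reagents that add atoms: none
Why: Chan–Lam–Evans etherification, in which the phenoxide and the aryl group of 4 are assembled on copper and C–O reductive elimination from a trivalent copper centre gives the diaryl ether at room temperature, conditions that leave both aryl bromides untouched and that tolerate ortho substituents on the phenol partner.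

Step 3
Reactants: 6 oct-1-en-7-yne
Product: 8 triisopropyl(oct-7-en-1-yn-1-yl)silane, via lithium oct-7-en-1-yn-1-ide 7 (not isolated)
Conditions: n-BuLi, THF, −78 °C; then TIPSCl, −78 °C to rt
Reagents that add atoms: chlorotriisopropylsilane (TIPSCl), CC(C)[Si](Cl)(C(C)C)C(C)C
Why: Deprotonation of the terminal alkyne and C-silylation of the lithium acetylide (alkyne protection), the alkene being inert to both reagents.

Step 4
Reactants: 5 1-bromo-2-(3-bromo-5-methoxyphenoxy)-3,5-dimethoxybenzene; 8 triisopropyl(oct-7-en-1-yn-1-yl)silane
Product: 10 1-{2,4-dimethoxy-6-[8-(triisopropylsilyl)oct-7-yn-1-yl]phenoxy}-3-methoxy-5-[8-(triisopropylsilyl)oct-7-yn-1-yl]benzene, via 9-[8-(triisopropylsilyl)oct-7-yn-1-yl]-9-borabicyclo[3.3.1]nonane 9 (not isolated)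
Conditions: 8 (2.6 equiv), 9-BBN dimer (1.25 equiv), THF, 0 °C to rt; then 5 (1 equiv), Pd(OAc)2, SPhos, aq. K3PO4, THF, 65 °C
Reagents that add atoms: none
Why: 9-BBN adds anti-Markovnikov to the terminal alkene of 8 far faster than to the TIPS-shielded internal alkyne, and the primary alkylborane 9, activated by aqueous phosphate, transmetallates to the arylpalladium bromide formed at each C–Br bond of 5 (double B-alkyl Suzuki–Miyaura coupling, SPhos coping with the electron-rich rings and the ortho ether), the TIPS group surviving warm aqueous base that could strip a trimethylsilyl alkyne.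

Step 5
Reactants: 10 1-{2,4-dimethoxy-6-[8-(triisopropylsilyl)oct-7-yn-1-yl]phenoxy}-3-methoxy-5-[8-(triisopropylsilyl)oct-7-yn-1-yl]benzene
Product: 11 1-[2,4-dimethoxy-6-(oct-7-yn-1-yl)phenoxy]-3-methoxy-5-(oct-7-yn-1-yl)benzene
Conditions: TBAF, wet THF, 0 °C to rt
Reagents that add atoms: none
Why: Fluoride-mediated protodesilylation, in which fluoride attacks silicon, the acetylide is expelled and protonated by water, and the aryl methyl ethers and the diaryl ether are unaffected.

Step 6
Reactants: 11 1-[2,4-dimethoxy-6-(oct-7-yn-1-yl)phenoxy]-3-methoxy-5-(oct-7-yn-1-yl)benzene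
Product: 12 macrocyclic 1,3-diyne trimethyl ether (22-membered cyclophane; bridge –(CH2)6–C≡C–C≡C–(CH2)6– from position 6 of ring B to position 3 of ring A; methoxy groups at position 1 of ring A and positions 2 and 4 of ring B)
Conditions: Cu(OAc)2 (10 equiv), pyridine, 60 °C, 11 added by syringe pump over 24 h, final concentration about 1 mM
Reagents that add atoms: none
Why: In this Eglinton oxidative homocoupling, acetate and pyridine assist deprotonation of each terminal alkyne to a copper acetylide, and divalent copper oxidises the pair, most plausibly within a dinuclear acetylide complex, so that C8 and C9 are joined as the central bond of a conjugated 1,3-diyne while two equivalents of monovalent copper are released. The closest known reaction type is the Eglinton (Glaser-type) macrocyclisation of α,ω-diynes to cyclic 1,3-diynes under high dilution. The one ring formed is the 22-membered cyclophane, closed end-to-end by intramolecular sp–sp coupling of the two arm termini, and the linear C7–C10 unit should be spanned without strain by two hexamethylene tethers. No stereocentre arises and there is no regiochemical choice, because the two reacting carbons are equivalent terminal alkyne carbons at the point of the ring most remote from the crowded diaryl ether oxygen. The only selectivity needed is ring closure over oligomerisation, secured by slow addition of 11 into a large excess of Cu(OAc)2 so that the stationary concentration of uncoupled alkyne stays very low, and aided by the ortho (ring B) and meta (ring A) attachment of the arms around the bent diaryl ether, which lets their ends converge. Methyl ethers and the diaryl ether are inert to Cu(OAc)2 in pyridine.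

Step 7
Reactants: 12 macrocyclic 1,3-diyne trimethyl ether
Product: 13 tri-O-methylgrevirobstol B (22-membered cyclophane; bridge –(CH2)16– from position 6 of ring B to position 3 of ring A; methoxy groups at position 1 of ring A and positions 2 and 4 of ring B)
Conditions: H2 (1 atm), Pd/C, EtOAc, rt
Reagents that add atoms: none
Why: Heterogeneous catalytic hydrogenation adds four equivalents of H2 across the conjugated diyne to give the saturated hexadecamethylene bridge, while the arenes, aryl methyl ethers and diaryl ether are inert at ambient pressure.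

Step 8
Reactants: 13 tri-O-methylgrevirobstol B
Product: 14 grevirobstol B (free hydroxyls at position 1 of ring A and positions 2 and 4 of ring B)
Conditions: BBr3 (6 equiv), CH2Cl2, −78 °C to rt; then H2O
Reagents that add atoms: none
Why: Lewis-acid ether cleavage, in which BBr3 coordinates each methoxy oxygen and bromide attacks the methyl carbon by SN2, whereas the diaryl ether oxygen, flanked only by sp2 carbons, cannot be cleaved this way, and aqueous work-up hydrolyses the aryl borates to the triol.

Compound list
1 | 2-bromo-4,6-dimethoxybenzaldehyde | COc1cc(Br)c(C=O)c(OC)c1 | starting material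
2 | 2-bromo-4,6-dimethoxyphenyl formate (formed in the flask, not isolated) | COc1cc(Br)c(OC=O)c(OC)c1 | intermediate
3 | 2-bromo-4,6-dimethoxyphenol | COc1cc(Br)c(O)c(OC)c1 | intermediate
4 | (3-bromo-5-methoxyphenyl)boronic acid | COc1cc(Br)cc(c1)B(O)O | starting material
5 | 1-bromo-2-(3-bromo-5-methoxyphenoxy)-3,5-dimethoxybenzene | COc1cc(Br)cc(Oc2c(Br)cc(OC)cc2OC)c1 | intermediate
6 | oct-1-en-7-yne | C=CCCCCC#C | starting material
7 | lithium oct-7-en-1-yn-1-ide (formed in the flask, not isolated) | [Li]C#CCCCCC=C | intermediate
8 | triisopropyl(oct-7-en-1-yn-1-yl)silane | C=CCCCCC#C[Si](C(C)C)(C(C)C)C(C)C | intermediate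
9 | 9-[8-(triisopropylsilyl)oct-7-yn-1-yl]-9-borabicyclo[3.3.1]nonane (formed in the flask, not isolated) | CC(C)[Si](C(C)C)(C(C)C)C#CCCCCCCB1C2CCCC1CCC2 | intermediate
10 | 1-{2,4-dimethoxy-6-[8-(triisopropylsilyl)oct-7-yn-1-yl]phenoxy}-3-methoxy-5-[8-(triisopropylsilyl)oct-7-yn-1-yl]benzene | CC(C)[Si](C(C)C)(C(C)C)C#CCCCCCCc1cc(OC)cc(Oc2c(OC)cc(OC)cc2CCCCCCC#C[Si](C(C)C)(C(C)C)C(C)C)c1 | intermediate
11 | 1-[2,4-dimethoxy-6-(oct-7-yn-1-yl)phenoxy]-3-methoxy-5-(oct-7-yn-1-yl)benzene | C#CCCCCCCc1cc(OC)cc(Oc2c(OC)cc(OC)cc2CCCCCCC#C)c1 | intermediate
12 | macrocyclic C7–C10 1,3-diyne trimethyl ether (22-membered ring; methoxy groups at position 1 of ring A and positions 2 and 4 of ring B) | COc1cc2cc(c1)Oc1c(OC)cc(OC)cc1CCCCCCC#CC#CCCCCCC2 | intermediate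
13 | tri-O-methylgrevirobstol B (saturated 22-membered ring; methoxy groups at position 1 of ring A and positions 2 and 4 of ring B) | COc1cc2cc(c1)Oc1c(OC)cc(OC)cc1CCCCCCCCCCCCCCCC2 | intermediate
14 | grevirobstol B | Oc1cc2cc(c1)Oc1c(O)cc(O)cc1CCCCCCCCCCCCCCCC2 | target

Total step count: 8. Longest linear sequence: 7 steps (steps 1, 2, 4, 5, 6, 7, 8 from compound 1); step 3 is a one-step side branch.

Steps most likely to fail

1. Step 6 (macrocyclisation). Intermolecular alkyne coupling may outpace ring closure and lead to open-chain or cyclic oligomers. The fallback forms the same C8–C9 bond by olefin metathesis and sets out from dibromide 5. Nona-1,8-diene, used in excess, is mono-hydroborated with 9-BBN to 9-(non-8-en-1-yl)-9-borabicyclo[3.3.1]nonane F1, and surplus diene is removed under vacuum. F1 is coupled twice with 5 under the conditions of step 4 to give 1-[2,4-dimethoxy-6-(non-8-en-1-yl)phenoxy]-3-methoxy-5-(non-8-en-1-yl)benzene F2. Ring-closing metathesis with second-generation Grubbs catalyst, RuCl2(=CHPh)(H2IMes)(PCy3), in dilute CH2Cl2 at 40 °C, should expel ethene and give the macrocyclic C8=C9 alkene trimethyl ether F3, expected as an E/Z mixture of no consequence. Hydrogenation (H2, Pd/C, EtOAc) then rejoins the route at compound 13.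

2. Step 2 (diaryl ether formation). Aryl transfer to the doubly ortho-substituted phenoxide may be slow, so that protodeboronation and oxidative homocoupling of the boronic acid, and oxidative degradation of the electron-rich phenol, consume the partners. The fallback is a metal-free O-arylation with a diaryliodonium salt and sets out from phenol 3. 1-Bromo-3-iodo-5-methoxybenzene is oxidised with mCPBA and TsOH·H2O in MeCN and trapped with 1,3,5-trimethoxybenzene to give (3-bromo-5-methoxyphenyl)(2,4,6-trimethoxyphenyl)iodonium 4-methylbenzenesulfonate F4. The potassium phenoxide of 3 (K2CO3 or KOt-Bu, MeCN, 50 °C) adds to the trivalent iodine centre, and ligand coupling transfers the 3-bromo-5-methoxyphenyl group in preference to the electron-rich trimethoxyphenyl group. This rejoins the route at compound 5.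

3. Step 4 (double arm installation). The second coupling at the ortho-flanked ring-B bromide may stall, with protodebromination and β-hydride elimination of the alkylpalladium intermediate competing. The fallback builds the arms by sp–sp2 coupling and chain extension and sets out from dibromide 5. Double Sonogashira coupling with hex-5-yn-1-ol (Pd(PPh3)2Cl2, CuI as monovalent copper iodide, Et3N, 80 °C) gives 6-{3-[2-(6-hydroxyhex-1-yn-1-yl)-4,6-dimethoxyphenoxy]-5-methoxyphenyl}hex-5-yn-1-ol F5. Hydrogenation (H2, Pd/C, EtOAc) gives 6-{3-[2-(6-hydroxyhexyl)-4,6-dimethoxyphenoxy]-5-methoxyphenyl}hexan-1-ol F6. Mesylation (MsCl, Et3N, CH2Cl2, 0 °C) gives the bis(methanesulfonate) of that diol F7. Displacement of both mesylates with LiC≡CH·H2NCH2CH2NH2 (lithium acetylide–ethylenediamine complex) in DMSO at rt rejoins the route at compound 11, so that steps 3 and 5 are no longer needed.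

Further compounds
F1 | step 6 | 9-(non-8-en-1-yl)-9-borabicyclo[3.3.1]nonane | C=CCCCCCCCB1C2CCCC1CCC2
F2 | step 6 | 1-[2,4-dimethoxy-6-(non-8-en-1-yl)phenoxy]-3-methoxy-5-(non-8-en-1-yl)benzene | C=CCCCCCCCc1cc(OC)cc(Oc2c(OC)cc(OC)cc2CCCCCCCC=C)c1
F3 | step 6 | macrocyclic C8=C9 alkene trimethyl ether (22-membered ring, E/Z mixture) | COc1cc2cc(c1)Oc1c(OC)cc(OC)cc1CCCCCCCC=CCCCCCCC2
F4 | step 2 | (3-bromo-5-methoxyphenyl)(2,4,6-trimethoxyphenyl)iodonium 4-methylbenzenesulfonate | COc1cc(Br)cc([I+]c2c(OC)cc(OC)cc2OC)c1.Cc1ccc(cc1)S(=O)(=O)[O-]
F5 | step 4 | 6-{3-[2-(6-hydroxyhex-1-yn-1-yl)-4,6-dimethoxyphenoxy]-5-methoxyphenyl}hex-5-yn-1-ol | OCCCCC#Cc1cc(OC)cc(Oc2c(OC)cc(OC)cc2C#CCCCCO)c1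
F6 | step 4 | 6-{3-[2-(6-hydroxyhexyl)-4,6-dimethoxyphenoxy]-5-methoxyphenyl}hexan-1-ol | OCCCCCCc1cc(OC)cc(Oc2c(OC)cc(OC)cc2CCCCCCO)c1
F7 | step 4 | 6-{3-[2-(6-methanesulfonyloxyhexyl)-4,6-dimethoxyphenoxy]-5-methoxyphenyl}hexyl methanesulfonate | CS(=O)(=O)OCCCCCCc1cc(OC)cc(Oc2c(OC)cc(OC)cc2CCCCCCOS(C)(=O)=O)c1
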